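(The data were computed for substances that don't exist; scatter was added.)

Your hunch, that winter read at 15 h ends richer in E than summer read at 8.0 h, gets a quick number from me, and I expect it not to survive.

in all of them: L 10 mM
- Thursday's: J 0.050 M; E 0.050 M; G 0.40 M; run made earlier
- Monday's: J 0.20 M; E 0.20 M; G 0.40 M; run made earlier
- winter: J 0.10 M; E 0.10 M; G 0.400 M; time 15 h
- summer: J 0.10 M; E 0.10 M; G 0.400 M; time 8.0 h

| run | time / h | E / % | J / % |
|---|---|---|---|
| Thursday's | 1.00 | 47.7 | 48.9 |
| Thursday's | 2.00 | 46.8 | 46.8 |
| Thursday's | 5.00 | 44.5 | 42.6 |
| Thursday's | 12.0 | 36.8 | 38.4 |
| Monday's | 1.00 | 46.7 | 46.9 |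
| Monday's | 2.00 | 46.2 | 47.0 |
| Monday's | 5.00 | 43.5 | 44.4 |
| Monday's | 12.0 | 37.9 | 38.1 |

(each reading ± 1 percentage point)

- L is single-handed; J and E are mirror images of each other, charged as a racemate, each of them at the stated concentration
- the numbers in the tables scatter by 1 percentage point (one standard deviation)
- an excess is the difference of the two amounts in percent of their sum
- an excess is below zero if the other one leads

- the flask that ends with the higher excess of E over J among what is left of the two, or "neither" when 2 percentage points or less lies between them (winter / summer / neither)
- excess of E over J among what is left of the two at the end, winter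
- excess of E over J among what is left of the two at the end, summer

At the last reading, 12.0 h, Thursday's flask holds 75.2% of its J and E together, and Monday's 76.0%, although [J] was 0.050 M in one and 0.20 M in the other. The part lost does not follow the charge, so I take the loss as first order in the substrate, and your [J] of 0.10 M lies between the two. That gives one clock, the loss half-life of the pair, the time per halving of J and E together, read as an average over the first 12.0 h and carried on as an estimate, and I count how many of these each flask gets:

half-life = 12.0 h × ln(2) / ln(1 / 75.6%) = 29.7 h

winter: 0.504 half-lives, leaving 70.5%

summer: 0.269 half-lives, leaving 83.0%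

The mean excess of E over J at those last readings is −1.20%, a reading with 1 percentage point of scatter on each amount. If it grew in step with the count, the flasks would stand 0.7 points apart, less than the margin of 2 points. So I say neither.

The forecast, from the same runs, reads “Both enantiomers fall at the same fractional rate” and gives −1% for winter (−2.7% to 0.7%) and −0.6% for summer (−1.5% to 0.4%), so neither, with a gap narrower than mine.

    G + L + E → L + D (k = 0.00134 /M²/s)
    G + L + J → L + X (k = 0.00370 /M²/s)
    J ⇌ E (k = 3.45 × 10⁻⁴ /s)
    2 G → Z (k = 2.50 × 10⁻⁵ /M/s)

The flasks give neither: winter ends at 0.283%, summer at 0.400%, both inside the forecast's ranges. Winter keeps 71% of its J and summer 80%, near my count, but G stands at 41% of its charge in winter and 57% in summer at the end, so the loss is not pseudo-first-order and my clock is an average. The relaxation of J and E has a half-life of 0.279 h, short against 15 h. A neighbour of summer has [L] at 0.040 M; both loss steps carry [L], so its count becomes 1.08 half-lives, leaving 47.4%. That neighbour keeps 46% of its J and 47% of its E, and its excess of E over J is 1.31%.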